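I began with the easy step. In birch, the asked flask followed so far, L read 0.1% at 180 min while E stayed near 67.6%, so about a third of the L charged stood in neither reading.

| flask | L | Z | Q | temperature | remark | time |
|---|---|---|---|---|---|---|
| birch | 0.61 M | 0.95 equiv | 0.183 M | 20 °C | the very flask that is asked about, followed so far |  |
| larch | 0.61 M | 0.95 equiv | 0.183 M | 15 °C | run made earlier |  |
| flask | 0.61 M | 0.950 equiv | 0.183 M | 20 °C |  | 12 h |

| run | time / min | E / % | L / % |
|---|---|---|---|
| birch | 80.0 | 67.8 | 0.7 |
| birch | 180 | 67.3 | 0.1 |
| birch | 360 | 67.4 | 0.3 |
| birch | 600 | 67.8 | 0.4 |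
| larch | 80.0 | 62.4 | 7.5 |
| larch | 180 | 66.8 | 0.5 |
| larch | 360 | 66.9 | 0 |
| larch | 600 | 67.0 | 0 |

(each reading ± 0.3 percentage points)

* E, in percent of the L first charged, at 12 h
* the remedy with the largest gain of E, or "none" below 2 percentage points (north-west / south-west / west / north-east / none)
* E present, with what was taken out counted in, in percent of the L first charged, after north-west
* E present, with what was taken out counted in, in percent of the L first charged, after south-west

- north-west: change nothing and wait 12 h more
- south-west: at 12 h take out 90% of the E then present, then wait 12 h
- west: at 12 h raise the temperature by 25 K, then wait 12 h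
- north-east: at 12 h add Z, 100% of the amount charged, then wait 12 h

- E taken out counts as made
- additions bring no volume worth counting

I then followed one molecule of Z, supposing that each E takes one Z. At its fork it either ends in E or does not, and birch gives the Z chance, the plateau of E per equivalent of Z charged: 0.711. My own reckoning supposed that the missing L was still waiting for Z, with Z as the limiting reagent. Then the Z added in north-east, at that chance, offers 67.6% of the L charge, more than the gap of 32.4%. So I committed to north-east, with a gain equal to the gap.

The forecast gave 67.5% at 12 h, 67.5% after north-west, 67.5% after south-west and none as the best remedy, holding that “adding more does nothing”. On that last point it differs from my reckoning.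

The flask gave 67.8% at 12 h, 67.8% after north-west and 67.8% after south-west. The best remedy was north-east, with 32 percentage points gained. At 720 min the flask held D at 32.2% of the L charged and free Z at 0%. The offer of 67.6% stood above that D, and the gain matched the D.

    L → D (k = 0.0610 min⁻¹, Ea = 91.0 kJ mol⁻¹)
    Z → G (k = 0.470 min⁻¹, Ea = 79.0 kJ mol⁻¹)
    D + G → E (k = 0.370 M⁻¹ min⁻¹, Ea = 67.0 kJ mol⁻¹)
    Z + Q → X (k = 2.70 M⁻¹ min⁻¹, Ea = 48.0 kJ mol⁻¹)
    (constants at 20 °C)

In a neighbour flask, like this one but charged with 0.240 equiv of Z, the Z chance gives 17.1% of E. That neighbour flask gave less, 13.0%, with D at 87.0% of the L charged and Q at 63.4% of its own charge.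

Readings and results come from a simulation for substances that don't exist.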